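**Retrosynthetic overview**
1. Target 11 ⇒ bis(N‑acylsultam) 8 + 2 agmatine: both amide bonds are made last by aminolysis, which also releases the two auxiliaries.
2. 8 ⇒ 2 × N‑p‑coumaroyl sultam 5 by a one‑pot oxidative 8–5′ radical dimerisation: C8–C5′ bond first, then O4′–C7 closure through a quinone methide, with the auxiliary setting C3 and trans closure setting C2.
3. 5 ⇒ N‑acryloyl sultam 3 + 4‑iodophenol (Heck); 3 ⇒ camphorsultam 1 + acryloyl chloride.
4. Ring order: both benzene rings are bought; the only ring made is the dihydrofuran, by C3–C3a bond formation and then O1–C2 bond formation, both in step 3.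

Assumption: the auxiliary's facial sense in step 3 follows the non‑chelated N‑acyl bornanesultam model (C=O anti to SO2, s‑cis radical, bonding on the Cα‑Re face of the (2R)‑sultam amide); this was assigned from a model and not from a measured result, and if it proves reversed the equally available (2S)‑sultam is used with nothing else changed.

**Step 1**
Reactants: 1 (2R)‑bornane‑10,2‑sultam [(1S)‑(−)‑2,10‑camphorsultam]; 2 acryloyl chloride
Product: 3 N‑acryloyl‑(2R)‑bornane‑10,2‑sultam
Conditions: Et3N (1.5 equiv), DMAP (5 mol%), CuCl (trace), CH2Cl2, −10 °C → rt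
Reagents that add atoms: none
Why: DMAP‑catalysed N‑acylation of the sulfonamide N–H by an acid chloride, with CuCl suppressing acrylate polymerisation and no stereocentre touched.

**Step 2**
Reactants: 3 N‑acryloyl‑(2R)‑bornane‑10,2‑sultam; 4 4‑iodophenol
Product: 5 N‑[(E)‑4‑hydroxycinnamoyl]‑(2R)‑bornane‑10,2‑sultam
Conditions: Pd(OAc)2 (3 mol%), n‑Bu4NCl (1 equiv), NaHCO3 (2.5 equiv), DMF, 60 °C
Reagents that add atoms: none
Why: Ligand‑free Mizoroki–Heck arylation (Jeffery conditions) of the acrylamide, where syn‑insertion and syn‑β‑hydride elimination give only the E‑alkene and the mild bicarbonate base tolerates the free phenol and the acyl sultam.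

**Step 3**
Reactants: 5 N‑[(E)‑4‑hydroxycinnamoyl]‑(2R)‑bornane‑10,2‑sultam (2 molecules)
Product: 8 (2R,3R)‑trans‑dihydrobenzofuran bis(N‑acylsultam), via phenoxyl radical 6 (not isolated), via 8–5′ quinone methide 7 (not isolated)
Conditions: Ag2O (0.55 equiv), dry CH2Cl2, rt, dark, 20 h; filter through Celite, SiO2, then recrystallise (EtOAc–hexane) to a single diastereomer; recovered 5 recycled
Reagents that add atoms: none
Why: Biomimetic oxidative phenol coupling, known in type for sultam amides of ferulic acid: Ag(I) one‑electron oxidation gives radical 6; radical–radical 8–5′ coupling takes place on the Cα‑Re face of the C8 centre (s‑cis, C=O anti to SO2, Si face blocked by the pseudo‑axial sulfonyl oxygen), fixing C3 as R; rearomatisation gives quinone methide 7, whose intramolecular phenol oxa‑Michael closure puts the aryl group trans to the C3 acyl group, fixing C2 as R; the minor (2S,3S) diastereomer is removed at this stage, so enantiopurity after auxiliary removal equals the diastereomeric purity of 8.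

**Step 4**
Reactants: 8 (2R,3R)‑trans‑dihydrobenzofuran bis(N‑acylsultam); 9 agmatine sulfate (6 equiv)
Product: 11 (2R,3R)‑hordatine A (target), via mono‑agmatine amide 10 (not isolated)
Conditions: NaOH (1 equiv per 9, aq.), 2‑hydroxypyridine (0.5 equiv), DMSO–H2O 9:1, 35 °C, 36 h; RP‑HPLC (0.1% TFA), then OH−‑form anion‑exchange resin to the free base
Reagents that add atoms: none
Why: Double aminolysis of the activated N‑acyl‑N‑sulfonyl amides (N‑acylsultam cleavage by a primary amine, assisted by 2‑pyridone bifunctional catalysis); only the primary amine of agmatine is free while the guanidine stays protonated, the medium is too weakly basic for E1cB opening of the dihydrofuran, and the trans C2/C3 arrangement is the thermodynamic one, so neither stereocentre is scrambled (the order of the two acyl transfers is immaterial).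

**Compound list**
1 | (2R)‑bornane‑10,2‑sultam, (1S)‑(−)‑2,10‑camphorsultam, (3aS,6R,7aR) | N1[C@@H]2C[C@H]3CC[C@]2(CS1(=O)=O)C3(C)C | starting material
2 | acryloyl chloride | C=CC(=O)Cl | starting material
3 | N‑acryloyl‑(2R)‑bornane‑10,2‑sultam | C=CC(=O)N1[C@@H]2C[C@H]3CC[C@]2(CS1(=O)=O)C3(C)C | intermediate
4 | 4‑iodophenol | Oc1ccc(I)cc1 | starting material
5 | N‑[(E)‑3‑(4‑hydroxyphenyl)prop‑2‑enoyl]‑(2R)‑bornane‑10,2‑sultam | O=C(/C=C/c1ccc(O)cc1)N1[C@@H]2C[C@H]3CC[C@]2(CS1(=O)=O)C3(C)C | intermediate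
6 | phenoxyl radical of 5 (spin delocalised to C8 and the ortho carbons) | O=C(/C=C/c1ccc([O])cc1)N1[C@@H]2C[C@H]3CC[C@]2(CS1(=O)=O)C3(C)C | intermediate (not isolated)
7 | (8S)‑8–5′‑coupled p‑quinone methide: C8 carries H, the acyl sultam, the 2‑hydroxy‑5‑[(E)‑2‑(sultam‑carbonyl)vinyl]phenyl group and the CH=(4‑oxocyclohexa‑2,5‑dienylidene) unit | O=C(/C=C/c1ccc(O)c(c1)[C@@H](C(=O)N1[C@@H]2C[C@H]3CC[C@]2(CS1(=O)=O)C3(C)C)C=C1C=CC(=O)C=C1)N1[C@@H]2C[C@H]3CC[C@]2(CS1(=O)=O)C3(C)C | intermediate (not isolated)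
8 | (2R,3R)‑trans‑2‑(4‑hydroxyphenyl)‑2,3‑dihydrobenzofuran with C3–CO–[(2R)‑sultam] and C5–(E)‑CH=CH–CO–[(2R)‑sultam] | O=C(/C=C/c1ccc2c(c1)[C@@H](C(=O)N1[C@@H]3C[C@H]4CC[C@]3(CS1(=O)=O)C4(C)C)[C@H](c1ccc(O)cc1)O2)N1[C@@H]2C[C@H]3CC[C@]2(CS1(=O)=O)C3(C)C | intermediate
9 | agmatine sulfate, (4‑aminobutyl)guanidine·H2SO4 | NCCCCN=C(N)N.OS(=O)(=O)O | starting material
10 | mono‑agmatine amide: C5 (E)‑acrylamide of agmatine formed, C3 acyl sultam still in place, (2R,3R) | NC(N)=NCCCCNC(=O)/C=C/c1ccc2c(c1)[C@@H](C(=O)N1[C@@H]3C[C@H]4CC[C@]3(CS1(=O)=O)C4(C)C)[C@H](c1ccc(O)cc1)O2 | intermediate (not isolated)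
11 | (2R,3R)‑trans‑hordatine A, CNP0497893.1 | NC(N)=NCCCCNC(=O)/C=C/c1ccc2c(c1)[C@@H](C(=O)NCCCCN=C(N)N)[C@H](c1ccc(O)cc1)O2 | target

**Totals**
Total step count: 4. Longest linear sequence: 4 (1 → 3 → 5 → 8 → 11).

**Three steps most likely to fail, with fallbacks**

Step 3 (highest risk): the yield is likely modest (about 30–40% is typical for coumarate‑type 8–5′ couplings), the product phenol can be over‑oxidised, and the facial selectivity and its sense are uncertain. The fallback sets out from 9 and comes back at 11, giving up auxiliary control and using the biosynthetic dimerisation itself on the fully elaborated monomer. Compound 9 is N‑acylated with commercial (E)‑4‑hydroxycinnamic acid (EDC·HCl, N‑hydroxysuccinimide, NaHCO3, aqueous dioxane; only the primary amine reacts, the guanidinium is inert) to give p‑coumaroylagmatine F1. F1 is dimerised with horseradish peroxidase/H2O2 in pH 6 aqueous buffer to give racemic trans‑hordatine A F2. Preparative chiral HPLC of F2 then separates 11 from the (2S,3S)‑enantiomer F3.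

Step 4: the enoyl sultam may react sluggishly or undergo aza‑Michael addition, and base could open the dihydrofuran. The fallback sets out from 8 and comes back at 11. Compound 8 is cleaved with LiOH/H2O2 in THF–H2O at 0 °C (a hydroperoxide nucleophile of low basicity, with the sultam recovered) to give the (2R,3R)‑diacid F4. F4 is converted with N‑hydroxysuccinimide/EDC·HCl in DMF into the bis(N‑hydroxysuccinimide) ester F5. F5 is treated with 9 and NaHCO3 in aqueous acetone at about pH 8 to give 11.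

Step 2: the free phenol and the electrophilic acryloyl sultam may not coexist well under Pd/base (oxa‑Michael addition, acyl transfer, Pd black). The fallback sets out from 3 and comes back at 5. Compound 3 undergoes olefin cross‑metathesis with commercial 4‑acetoxystyrene (Hoveyda–Grubbs II, 3 mol%, CH2Cl2, 40 °C; E‑selective) to give N‑[(E)‑4‑acetoxycinnamoyl]‑(2R)‑bornane‑10,2‑sultam F6. The aryl acetate of F6 is removed with pyrrolidine (1.05 equiv, CH2Cl2, 0 °C), which leaves the acyl sultam intact and gives 5.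

**Further compounds**
F1 | step 3 | p‑coumaroylagmatine | NC(N)=NCCCCNC(=O)/C=C/c1ccc(O)cc1
F2 | step 3 | racemic trans‑hordatine A (1:1 mixture of 11 and F3) | NC(N)=NCCCCNC(=O)/C=C/c1ccc2c(c1)[C@@H](C(=O)NCCCCN=C(N)N)[C@H](c1ccc(O)cc1)O2.NC(N)=NCCCCNC(=O)/C=C/c1ccc2c(c1)[C@H](C(=O)NCCCCN=C(N)N)[C@@H](c1ccc(O)cc1)O2
F3 | step 3 | (2S,3S)‑hordatine A (enantiomer of 11) | NC(N)=NCCCCNC(=O)/C=C/c1ccc2c(c1)[C@H](C(=O)NCCCCN=C(N)N)[C@@H](c1ccc(O)cc1)O2
F4 | step 4 | (2R,3R)‑trans‑5‑[(E)‑2‑carboxyvinyl]‑2‑(4‑hydroxyphenyl)‑2,3‑dihydrobenzofuran‑3‑carboxylic acid | OC(=O)/C=C/c1ccc2c(c1)[C@@H](C(=O)O)[C@H](c1ccc(O)cc1)O2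
F5 | step 4 | bis(N‑hydroxysuccinimide) ester of F4 | O=C(/C=C/c1ccc2c(c1)[C@@H](C(=O)ON1C(=O)CCC1=O)[C@H](c1ccc(O)cc1)O2)ON1C(=O)CCC1=O
F6 | step 2 | N‑[(E)‑4‑acetoxycinnamoyl]‑(2R)‑bornane‑10,2‑sultam | CC(=O)Oc1ccc(/C=C/C(=O)N2[C@@H]3C[C@H]4CC[C@]3(CS2(=O)=O)C4(C)C)cc1
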